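The readings come from a simulation from invented constants; scatter was added.

Suppose that each electrophile that reacts takes one nucleophile and frees one acid, and that this acid must sit on free base or on a further nucleophile: that balance holds at every moment.

| flask | electrophile | nucleophile | free base | remark | time |
|---|---|---|---|---|---|
| birch | 0.34 M | 0.442 M | 0.26 M | run made earlier |  |
| cedar | 0.34 M | 0.442 M | 0.38 M | run made earlier |  |
| green | 0.34 M | 0.442 M | 0.340 M |  | 40 h |
| grey | 0.34 M | 0.442 M | 0.440 M |  | 40 h |
| teal | 0.34 M | 0.442 M | 0.570 M |  | 40 h |

- birch (time / h: electrophile / %, target / %): 3.00: 52, 45; 6.00: 31, 67; 12.0: 15, 79; 20.0: 9, 78; 40.0: 7, 69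
- cedar (time / h: electrophile / %, target / %): 4.00: 41, 57; 10.0: 19, 75; 20.0: 9, 82; 30.0: 3, 78; 40.0: 1, 72

(scatter of a reading: 1.5 percentage points)

1. part of the electrophile that has reacted at the end, green
2. part of the electrophile that has reacted at the end, grey
3. part of the electrophile that has reacted at the end, teal
4. what raising the concentration of free base from its lowest to its highest value here does to the part of the electrophile that has reacted (changes below 5 percentage points count as none) (it rises / it falls / no change)

The reacted amount therefore cannot pass the nucleophile charge, nor half the sum of nucleophile and free base. The smaller of these over the electrophile charged is 115% for green, and I call it the acid ceiling. Grey has 130% and teal 130%, so in each of the three flasks the ceiling stands above the whole electrophile charge, and electrophile is the limiting reagent. Birch, with 103%, kept 7% of its electrophile at 40 h, and cedar, with 121%, kept 1%. Green's ceiling lies between those two, so I expect green slightly short of the 99.0% reacted that is read from cedar, grey and teal near that reading, and a rise under 5 percentage points.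

The forecast says 97.5%, 99.3% and 99.6% for green, grey and teal, and no change, on the ground “Grey and teal have ample capacity”.

The flasks give 98.0%, 98.2% and 98.3%, a change of 0.23 points: no change.

    acid set free + free base ⇌ salt of the base, settled at all times (K = 1.60 × 10⁵ M⁻¹)
    nucleophile + acid set free ⇌ protonated nucleophile, settled at all times (K = 430 M⁻¹)
    target ⇌ isomer of the product (K = 1.30, k = 0.00980 h⁻¹)
    2 electrophile → homo dimer (k = 6.80 × 10⁻⁵ M⁻¹ h⁻¹)
    electrophile + nucleophile ⇌ acid set free + target (K = 0.560, k = 0.650 M⁻¹ h⁻¹)

Green's ceiling of 115% lies above the 98.0% reached, with 23% of its nucleophile and 4.0% of its free base still unbound at 40.0 h. A neighbour like green but with 0.18 M of nucleophile has a ceiling of 52.9% and gives 52.6%, with 0.753% of its nucleophile left. Green has not come to rest: left until 400 h, its reacted part reaches 99.8%, while target falls from 73.5% to 43.5% and isomer of the product rises from 24.5% to 56.4%.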